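The numbers in the tables stem from a simulated flask on assumed constants; the scatter is artificial.

Start from 0.351: the product blue had made at its last reading, per unit of partner charged. Call this the partner's return. It is a reading with its scatter, taken at 3.00 min, earlier than the asked time.

| flask | substrate | partner | free catalyst | remark | time |
|---|---|---|---|---|---|
| blue | 0.30 M | 0.41 M | 13 mM | run made earlier |  |
| green | 0.30 M | 1.4 M | 13 mM | run made earlier |  |
| ash | 0.30 M | 0.300 M | 13 mM |  | 4.0 min |
| alder | 0.30 M | 0.500 M | 13 mM |  | 4.0 min |
| maple | 0.30 M | 0.800 M | 13 mM |  | 4.0 min |
| oak | 0.30 M | 1.00 M | 13 mM |  | 4.0 min |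

- blue (time / min: product / %): 0.250: 5; 0.500: 13; 1.33: 28; 3.00: 48
- green (time / min: product / %): 0.250: 6; 0.500: 12; 1.33: 33; 3.00: 66

(standard deviation of a reading: 1.5 percentage points)

- the earlier runs were read with a standard deviation of 1.5 percentage points
- "hardly changes" means that all values lie within two and a half points (for a concentration: within two and a half percent of the largest)

* amount of product at the end, in percent of the substrate charged for ash, alder, maple, oak, in this order
* how that number moves from the first to the last of them (falls all the way / rises all the way / rises, then falls / hardly changes / falls, then rises)

Run the two earlier flasks in slow motion. In the first instants they keep pace. At 0.500 min, blue reads 13% and green 12%, though green holds 3.41 times the partner. So at that reading the charge of partner does not stand out of a scatter of 1.5 percentage points. By 1.33 min the flasks have begun to part, at 28% against 33%. At 3.00 min they stand apart, at 48% against 66%. Over that last stretch blue gains 20 points and green 33 points, more than blue. The two flasks differ in their charge of partner, so read that gap as the partner's doing.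

Now freeze the return. Multiply it by each charge of partner and divide by the substrate charged. Ash gets 35.1% and alder 58.5%. Maple gets 93.7%. Now take green's last reading as a first-order fall in substrate and carry it on to 4.0 min. That gives 76.3%, less than maple's figure. I commit to this lower figure for maple and for oak.

The forecast gives 52%, 62%, 69% and 71%, and says the row rises all the way. Its ground is this: “That suggests saturation in the partner”. It stands higher than my reckoning at ash.

The flasks give 41.2%, 55.0%, 67.4% and 72.7%, and the row rises all the way.

    partner + free catalyst ⇌ catalyst intermediate A (K = 2.50 L mol⁻¹, k = 1.80 L mol⁻¹ s⁻¹)
    substrate + catalyst intermediate A ⇌ catalyst intermediate B (K = 250 L mol⁻¹, k = 23.0 L mol⁻¹ s⁻¹)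
    catalyst intermediate B ⇌ by-product + catalyst intermediate C (K = 28.0 M, k = 0.210 s⁻¹)
    catalyst intermediate C → free catalyst + product (k = 0.260 s⁻¹)
    catalyst intermediate C → spent catalyst (k = 0.00200 s⁻¹)
    partner → decomposed reagent (k = 0.0100 s⁻¹)

Ash returns 0.412, more than blue's reading. At the start of ash, the loss of partner to decomposed reagent runs at 0.43 of the forward binding of partner to free catalyst. At 4.00 min ash holds 0.173 M of decomposed reagent, with the partner, its limiting reagent, down to 0.611% of its charge and substrate still at 58.4%. Alder returns 0.330, with 0.327 M of decomposed reagent and partner at 1.21% of its charge.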